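**Plan**

- Retrosynthesis: (a) add H2 across one of the two identical C7=C8 bonds of a C2-symmetric 7,7′-diene-3,3′-diol. (b) Cut C1–C2 and C4–C5 of each ring A; this releases 3-methylbutan-2-one and leaves a ring B that carries CHO (C1) on the quaternary C10 and a C5=C6–C7=O enone. (c) Cut C5–C10 and C8–C9 of each ring B (Diels–Alder); this leads to (2E,6E)-2,7-dimethylocta-2,6-dienedial, which already holds C1, C9, C10, the C10 methyl groups and the C11–C11′ linker of both halves.
- Enabling feature: in each half C2–C3(O)–C4(CH3)2 is a masked 3-methylbutan-2-one with two nucleophilic α-carbons, and C1 and C5 both sit on the quaternary C10. Ring A can therefore close by α,α′-annulation of the ketone onto a 1,3-bis-electrophile (formyl C1, enone β-carbon C5). The C7=C8 alkene of the target marks where the enone carbonyl sat.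
- Forward order: dial → both rings B (two-fold Diels–Alder, then Saegusa–Ito) → both rings A in one operation ([3+3] aldol/Michael annulation) → ring A enones and ring B enol triflates → diene diol → mono-hydrogenation.
- Stereochemistry: C9 and C10 from the catalyst-controlled Diels–Alder reaction on the E-enal; C5 (trans fusion) by thermodynamic equilibration; C3 by dissolving-metal reduction (equatorial OH); C8 of the saturated half by hydrogen-atom-transfer hydrogenation (equatorial methyl).

Key step: step 5

Remark: each bicyclic half is numbered as in drimane (decalin C1–C10, gem-dimethyl on C4, methyl on C8 and on C10, C11 = the CH2 on C9). The halves are joined C11–C11′ by a two-carbon CH2–CH2 link; ring A is C1–C5/C10 and ring B is C5–C10.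
Remark: compounds 1, 2, 5 and 9 are taken as commercial. In the two-fold steps the half-reacted species undergo the same reaction at the second, equivalent site and are not numbered separately.

**Route**

Step 1
Reactants: 1 2,5-dimethoxytetrahydrofuran; 2 2-(triphenylphosphoranylidene)propanal (2.2 equiv; two molecules are incorporated)
Product: 4 (2E,6E)-2,7-dimethylocta-2,6-dienedial, via succinaldehyde 3 (not isolated)
Conditions: 0.1 M aq. HCl, 70 °C; NaHCO3; then 2 (2.2 equiv), CH2Cl2/H2O, 25 °C
Reagents that add atoms: none
Why: Acid hydrolysis of the bis-acetal unmasks succinaldehyde, and the stabilised formyl ylide then effects a two-fold Wittig olefination that should be E-selective and stop at the α-methyl enal stage, because the conjugated, α-branched product aldehydes react far more slowly than the aliphatic ones; no stereocentre is formed.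

Step 2
Reactants: 5 pent-1-en-3-one
Product: 6 (Z)-tert-butyldimethyl(penta-1,3-dien-3-yloxy)silane
Conditions: TBSOTf (1.1 equiv), Et3N (1.5 equiv), Et2O, 0 °C
Reagents that add atoms: tert-butyldimethylsilyl trifluoromethanesulfonate, CC(C)(C)[Si](C)(C)OS(=O)(=O)C(F)(F)F
Why: Soft enolisation of the ethyl ketone (silyl enol ether formation) should give the 2-silyloxydiene as the Z-enol ether, which places the terminal methyl on the outside of the s-cis diene as the Diels–Alder reaction requires.

Step 3
Reactants: 4 (2E,6E)-2,7-dimethylocta-2,6-dienedial; 6 (Z)-tert-butyldimethyl(penta-1,3-dien-3-yloxy)silane (2.6 equiv; two molecules are incorporated, one at each enal)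
Product: 7 6,6′-(ethane-1,2-diyl)bis[(1S,6S)-4-(tert-butyldimethylsilyloxy)-1,5-dimethylcyclohex-3-ene-1-carbaldehyde] (ring C5 epimers)
Conditions: 3,3-diphenyl-1-(2-methylphenyl)tetrahydro-1H,3H-pyrrolo[1,2-c][1,3,2]oxazaborole protonated with HN(SO2CF3)2 (40 mol%; the enantiomer that leaves the Cα-Si face of the enal open), CH2Cl2, −78 → −20 °C
Reagents that add atoms: none
Why: Two-fold enantioselective Diels–Alder reaction of the Lewis-acid-activated α-methyl enals, in which the silyloxy group directs its enol carbon (C8) to the β-carbon (C9) and C5 to the quaternary C10, suprafacial addition to the E-enal fixes the C9 side chain cis to the C10 methyl, and the catalyst sets the absolute configuration of C9 and C10 in each ring, the two independent events enriching the C2-symmetric diastereomer over the separable meso form (C8 forms without control, which is of no consequence because it becomes trigonal in step 7).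

Step 4
Reactants: 7 bis(silyl enol ether) dialdehyde
Product: 8 6,6′-(ethane-1,2-diyl)bis[(1S,6S)-1,5-dimethyl-4-oxocyclohex-2-ene-1-carbaldehyde] (ring C5 epimers)
Conditions: Pd(OAc)2 (20 mol%), O2 (1 atm), DMSO, 40 °C
Reagents that add atoms: none
Why: Saegusa–Ito oxidation, in which the silyl enol ether gives a C6 palladium enolate whose only β-hydrogens are on C5, so β-hydride elimination should deliver the C5=C6–C7=O enone regiospecifically and leave the neopentyl aldehyde and the stereocentres untouched.

Step 5
Reactants: 8 bis(enone aldehyde); 9 3-methylbutan-2-one (2.3 equiv; two molecules are incorporated, one at each half)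
Product: 13 1,1′-dihydroxy-11,11′-bidrimane-3,3′,7,7′-tetraone (9α-H and 10β-methyl in both halves; epimers at C1 and C5 and C8), via lithium 3-methylbut-1-en-2-olate 10 (not isolated), via dilithium bis-aldolate 11 (not isolated), via tetralithium bis-aldolate dianion 12 (not isolated)
Conditions: LiN(iPr)2 (2.3 equiv), 9, THF, −78 °C; 8 in THF, −78 °C; LiN(iPr)2 (2.3 equiv), −78 → 0 °C; AcOH, −78 °C
Reagents that add atoms: none
Why: Proposed new method: the kinetic lithium enolate of 9 (CH3 side, the future C2) adds to each non-enolisable, neopentyl formyl group (C1) of 8 in an aldol addition, and a second equivalent of amide base deprotonates each lithium aldolate at its α′-position, the isopropyl C–H (future C4), whose tetrasubstituted enolate closes ring A by intramolecular Michael addition to C5 of the C5=C6–C7=O enone. The closest known reaction types are the α′-deprotonation and C–C bond formation of lithium aldolate dianions (a β-oxido enolate does not eliminate) and the α,α′-annulation of ketones onto 1,3-bis-electrophiles. Each ring A closes in the 6-(enolendo)-exo-trig mode onto the ring B enone. C1 (carbinol) forms without control and is removed in step 6; C5 forms under kinetic control by attack anti to the pseudoaxial C10 methyl, which should favour the cis ring fusion or give a mixture, and is corrected by equilibration in step 6; C9 and C10 are untouched. The step needs 1,2-addition to CHO rather than to the enone (secured by the higher electrophilicity of the aldehyde at −78 °C) and enolisation at C4 rather than at C2 or C8 (the β-oxido group disfavours the C2 enolate, and irreversible cyclisation should drain the C4 enolate from any equilibrium with the C8 dienolate). It also needs the aldolate to cyclise before retro-aldol cleavage of the γ-formyl enone.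

Step 6
Reactants: 13 bis(1-hydroxy-3,7-dione)
Product: 14 11,11′-bi(drim-1-ene)-3,3′,7,7′-tetraone (5α-H; 8α-methyl; 9α-H; 10β-methyl in both halves)
Conditions: KOtBu (0.3 equiv), tBuOH/THF, 50 °C
Reagents that add atoms: none
Why: Base-mediated aldol dehydration (E1cB) gives each ring A enone, and under the same equilibrating conditions reversible retro-Michael/Michael reaction at C4–C5 and enolisation at C8 should funnel the mixture to the thermodynamically preferred isomer with trans ring fusion (in the cis isomer the fully substituted C4 is axial on ring B) and equatorial C8 methyl.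

Step 7
Reactants: 14 bis(1-ene-3,7-dione)
Product: 15 3,3′-dioxo-11,11′-bi(drima-1,7-diene)-7,7′-diyl bis(trifluoromethanesulfonate)
Conditions: Tf2O (2.5 equiv), 2,6-di-tert-butyl-4-methylpyridine (3 equiv), CH2Cl2, 0 → 25 °C
Reagents that add atoms: trifluoromethanesulfonic anhydride, O=S(=O)(OS(=O)(=O)C(F)(F)F)C(F)(F)F
Why: Enol triflate formation under thermodynamic control, in which the ring A enones cannot enolise (C4 and C10 are quaternary) and the C7 ketone should lose the C8 proton to give the more substituted C7=C8 triflate, the alternative axial C6 proton being shielded by the syn-axial methyl groups on C4 and C10.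

Step 8
Reactants: 15 bis(enol triflate)
Product: 16 11,11′-bi(drima-1,7-diene)-3,3′-dione
Conditions: Pd(OAc)2 (10 mol%), PPh3 (20 mol%), HCO2H (5 equiv), Bu3N (8 equiv), DMF, 60 °C
Reagents that add atoms: none
Why: Palladium-catalysed formate reduction of enol triflates (oxidative addition, formate exchange, decarboxylation to a palladium hydride, reductive elimination) should replace each C7–OTf by C7–H with the C7=C8 bond in place and tolerate the enones.

Step 9
Reactants: 16 bis(dienone)
Product: 17 11,11′-bi(drim-7-ene)-3β,3′β-diol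
Conditions: Li (excess), liquid NH3/THF, −78 °C; EtOH, −78 → −33 °C; NH4Cl
Reagents that add atoms: none
Why: Dissolving-metal reduction, in which each enone is reduced to its lithium enolate, protonation by EtOH releases the C3 ketone and further reduction should give the thermodynamically favoured equatorial 3β-alcohol (this sets C3), while the isolated trisubstituted alkenes are inert.

Step 10
Reactants: 17 C2-symmetric diene diol
Product: 18 target, 11-[(8βH)-3β-hydroxydriman-11-yl]drim-7-en-3β-ol
Conditions: Mn(dpm)3 [Mn(C11H19O2)3] (10 mol%), PhSiH3 (0.6 equiv), tBuOOH (0.8 equiv), iPrOH/CH2Cl2, 22 °C, stopped at partial conversion; recovered 17 resubmitted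
Reagents that add atoms: none
Why: Hydrogen-atom-transfer hydrogenation, in which a manganese hydride transfers H to C7 and the tertiary C8 radical should accept the second hydrogen in a product-like transition state so that the C8 methyl ends equatorial (8β-H; surface hydrogenation would add from the α-face and leave the methyl axial), and because the two alkenes of 17 are homotopic, saturation of either gives the same compound 18.

**Compound list**

1 | 2,5-dimethoxytetrahydrofuran (cis/trans mixture) | COC1CCC(OC)O1 | starting material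
2 | 2-(triphenylphosphoranylidene)propanal | CC(C=O)=P(c1ccccc1)(c1ccccc1)c1ccccc1 | starting material
3 | succinaldehyde (formed in the flask) | O=CCCC=O | intermediate
4 | (2E,6E)-2,7-dimethylocta-2,6-dienedial | O=C/C(C)=C/CC/C=C(C)/C=O | intermediate
5 | pent-1-en-3-one | C=CC(=O)CC | starting material
6 | (Z)-tert-butyldimethyl(penta-1,3-dien-3-yloxy)silane | C=C/C(O[Si](C)(C)C(C)(C)C)=C/C | intermediate
7 | 6,6′-(ethane-1,2-diyl)bis[(1S,6S)-4-(tert-butyldimethylsilyloxy)-1,5-dimethylcyclohex-3-ene-1-carbaldehyde]; ring C5 (= C8) unassigned | C([C@H]1C(C)C(O[Si](C)(C)C(C)(C)C)=CC[C@]1(C)C=O)C[C@H]1C(C)C(O[Si](C)(C)C(C)(C)C)=CC[C@]1(C)C=O | intermediate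
8 | 6,6′-(ethane-1,2-diyl)bis[(1S,6S)-1,5-dimethyl-4-oxocyclohex-2-ene-1-carbaldehyde]; ring C5 (= C8) unassigned | C([C@H]1C(C)C(=O)C=C[C@]1(C)C=O)C[C@H]1C(C)C(=O)C=C[C@]1(C)C=O | intermediate
9 | 3-methylbutan-2-one | CC(=O)C(C)C | starting material
10 | lithium 3-methylbut-1-en-2-olate (formed in the flask) | [Li+].[O-]C(=C)C(C)C | intermediate
11 | dilithium bis-aldolate: each CHO of 8 converted into CH(OLi)CH2C(=O)CH(CH3)2 (formed in the flask; C1 unassigned) | [Li+].[Li+].C([C@H]1C(C)C(=O)C=C[C@]1(C)C([O-])CC(=O)C(C)C)C[C@H]1C(C)C(=O)C=C[C@]1(C)C([O-])CC(=O)C(C)C | intermediate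
12 | tetralithium bis-aldolate dianion: 11 with each C3 ketone as its C3=C4 lithium enolate (formed in the flask) | [Li+].[Li+].[Li+].[Li+].C([C@H]1C(C)C(=O)C=C[C@]1(C)C([O-])CC([O-])=C(C)C)C[C@H]1C(C)C(=O)C=C[C@]1(C)C([O-])CC([O-])=C(C)C | intermediate
13 | 1,1′-dihydroxy-11,11′-bidrimane-3,3′,7,7′-tetraone; 9α-H and 10β-methyl in both halves; C1, C5 and C8 unassigned | C([C@H]1C(C)C(=O)CC2C(C)(C)C(=O)CC(O)[C@]12C)C[C@H]1C(C)C(=O)CC2C(C)(C)C(=O)CC(O)[C@]12C | intermediate
14 | 11,11′-bi(drim-1-ene)-3,3′,7,7′-tetraone; 5α-H, 8α-methyl (8β-H), 9α-H, 10β-methyl in both halves | C([C@H]1[C@H](C)C(=O)C[C@H]2C(C)(C)C(=O)C=C[C@]12C)C[C@H]1[C@H](C)C(=O)C[C@H]2C(C)(C)C(=O)C=C[C@]12C | intermediate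
15 | 3,3′-dioxo-11,11′-bi(drima-1,7-diene)-7,7′-diyl bis(trifluoromethanesulfonate); 5α-H, 9α-H, 10β-methyl | C([C@H]1C(C)=C(OS(=O)(=O)C(F)(F)F)C[C@H]2C(C)(C)C(=O)C=C[C@]12C)C[C@H]1C(C)=C(OS(=O)(=O)C(F)(F)F)C[C@H]2C(C)(C)C(=O)C=C[C@]12C | intermediate
16 | 11,11′-bi(drima-1,7-diene)-3,3′-dione; 5α-H, 9α-H, 10β-methyl | C([C@H]1C(C)=CC[C@H]2C(C)(C)C(=O)C=C[C@]12C)C[C@H]1C(C)=CC[C@H]2C(C)(C)C(=O)C=C[C@]12C | intermediate
17 | 11,11′-bi(drim-7-ene)-3β,3′β-diol; 5α-H, 9α-H, 10β-methyl | C([C@H]1C(C)=CC[C@H]2C(C)(C)[C@@H](O)CC[C@]12C)C[C@H]1C(C)=CC[C@H]2C(C)(C)[C@@H](O)CC[C@]12C | intermediate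
18 | 11-[(8βH)-3β-hydroxydriman-11-yl]drim-7-en-3β-ol (CNP0194061.1) | CC1=CC[C@H]2C(C)(C)[C@@H](O)CC[C@]2(C)[C@H]1CC[C@H]1[C@H](C)CC[C@H]2C(C)(C)[C@@H](O)CC[C@]12C | target

**Step count and risks**

Total: 10 steps. Longest linear sequence: 9 steps (steps 1, 3, 4, 5, 6, 7, 8, 9, 10 from compound 1).

Steps most likely to fail:

1. Step 5 (proposed new method). What may go wrong: enolisation at C8 of ring B, or retro-aldol cleavage of the aldolate, outruns formation of the C4 enolate, so ring closure stalls after the aldol stage. Fallback, from 8 back to 13: the kinetic lithium dienolate of commercial 3-methylbut-3-en-2-one (LiN(iPr)2, THF, −78 °C) is added to both formyl groups and quenched cold to give the bis(β-hydroxy isopropenyl ketone) F1. Cobalt-catalysed Michael cycloreduction (Co(dpm)2 [Co(C11H19O2)2], PhSiH3, ClCH2CH2Cl, 25 °C) should then hydrometalate the less hindered 1,1-disubstituted enone, form the C4 enolate regiospecifically without any base, and close ring A onto C5. Both reaction types are known.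

2. Step 6. What may go wrong: the retro-Michael/Michael equilibration is too slow or the ring-opened dienolate is diverted, so epimerisation at C5 stays incomplete and the kinetic cis ring fusion persists. Fallback, from 8 back to 14: the annulation of step 5 is quenched with Me3SiCl instead of AcOH, which traps the ring B enolate and the C1 alkoxide and gives the tetrakis(trimethylsilyl) compound F2. Saegusa–Ito oxidation (Pd(OAc)2, O2, DMSO) makes C5 trigonal in the bis(5-en-7-one) F3. Hydrogenation (H2, Pd/C (palladium on carbon), EtOAc) from the face opposite the C10 methyl should set 5α-H in the saturated tetraone F4. TsOH·H2O in benzene at 70 °C then removes the silyl ethers, dehydrates C1–C2 and equilibrates C8.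

3. Step 10. What may go wrong: over-reduction to the tetrahydro compound and insufficient facial selectivity of hydrogen delivery to the C8 radical. Fallback, from 14 to 18: one equivalent of Tf2O with the hindered pyridine gives the mono(enol triflate) F5, separated from 14 and 15 (this step is statistical). Formate reduction as in step 8 gives the mono-alkene trione F6. Ethane-1,2-dithiol with BF3·OEt2 converts the remaining C7 ketone into the dithiolane F7; the hindered, conjugated ring A carbonyls should react more slowly. Li in liquid NH3 with EtOH then cleaves both C–S bonds to CH2 and reduces both enones to the 3β-alcohols. The C8 methyl of the saturated half is the equatorial epimer already fixed by ketone equilibration in step 6.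

Further compounds
F1 | step 5 | 5,5′-(ethane-1,2-diyl)bis[4-(1-hydroxy-4-methyl-3-oxopent-4-en-1-yl)-4,6-dimethylcyclohex-2-en-1-one] (carbinol and ring C6 unassigned) | C([C@H]1C(C)C(=O)C=C[C@]1(C)C(O)CC(=O)C(C)=C)C[C@H]1C(C)C(=O)C=C[C@]1(C)C(O)CC(=O)C(C)=C
F2 | step 6 | 1,1′,7,7′-tetrakis(trimethylsilyloxy)-11,11′-bi(drim-6-ene)-3,3′-dione (C1, C5, C8 unassigned) | C([C@H]1C(C)C(O[Si](C)(C)C)=CC2C(C)(C)C(=O)CC(O[Si](C)(C)C)[C@]12C)C[C@H]1C(C)C(O[Si](C)(C)C)=CC2C(C)(C)C(=O)CC(O[Si](C)(C)C)[C@]12C
F3 | step 6 | 1,1′-bis(trimethylsilyloxy)-11,11′-bi(drim-5-ene)-3,3′,7,7′-tetraone (C1, C8 unassigned) | C([C@H]1C(C)C(=O)C=C2C(C)(C)C(=O)CC(O[Si](C)(C)C)[C@]12C)C[C@H]1C(C)C(=O)C=C2C(C)(C)C(=O)CC(O[Si](C)(C)C)[C@]12C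
F4 | step 6 | 1,1′-bis(trimethylsilyloxy)-11,11′-bidrimane-3,3′,7,7′-tetraone, 5α-H (C1, C8 unassigned) | C([C@H]1C(C)C(=O)C[C@H]2C(C)(C)C(=O)CC(O[Si](C)(C)C)[C@]12C)C[C@H]1C(C)C(=O)C[C@H]2C(C)(C)C(=O)CC(O[Si](C)(C)C)[C@]12C
F5 | step 10 | mono(enol triflate) of 14: one half C7=C8–OTf, other half 7-ketone | C([C@H]1C(C)=C(OS(=O)(=O)C(F)(F)F)C[C@H]2C(C)(C)C(=O)C=C[C@]12C)C[C@H]1[C@H](C)C(=O)C[C@H]2C(C)(C)C(=O)C=C[C@]12C
F6 | step 10 | 11-[(8βH)-3,7-dioxodrim-1-en-11-yl]drima-1,7-dien-3-one | C([C@H]1C(C)=CC[C@H]2C(C)(C)C(=O)C=C[C@]12C)C[C@H]1[C@H](C)C(=O)C[C@H]2C(C)(C)C(=O)C=C[C@]12C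
F7 | step 10 | 7′,7′-(ethane-1,2-diyldithio) ketal of F6 | C([C@H]1C(C)=CC[C@H]2C(C)(C)C(=O)C=C[C@]12C)C[C@H]1[C@H](C)C3(SCCS3)C[C@H]2C(C)(C)C(=O)C=C[C@]12C
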